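**Strategy**

The route rests on the disconnection between the side-chain carbinol carbon C1′ and the benzylic carbon C2′. A 4-silyloxybenzyl titanium triisopropoxide is added to the formyl group on C6 of an otherwise complete cis-2,6-disubstituted oxan-4-one. In one operation this joins both halves, creates the C1′ stereocentre and leaves the ring ketone C4=O untouched. The step exploits that C1′ lies next to C6, which carries ring oxygen O1: the C6–O1 bond steers a non-chelated Felkin–Anh addition to the 1′,6-anti alcohol, and the aldehyde/ketone reactivity gap makes protection of C4 unnecessary. The precursor aldehyde comes from a catalytic asymmetric hetero-Diels–Alder reaction.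

Key step: step 4

Remarks on the chemistry: TBS = tert-butyldimethylsilyl. Compounds 3 and 7 are taken as catalogue compounds. The (1R,2S)-aminoindanol-derived Cr(III) catalyst is assumed to expose the Re face of the aldehyde; its antipode would be taken if a test run showed the opposite sense. Locants in the text follow the target: oxan-4-one ring O1, C2 (aryl), C4 (C=O), C6 (side chain), then C1′ and C2′.

**Route**

Step 1
Reactants: 1 dehydrozingerone, (E)-4-(4-hydroxy-3-methoxyphenyl)but-3-en-2-one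
Product: 2 tert-butyl{4-[(1E)-3-(TBS-oxy)buta-1,3-dien-1-yl]-2-methoxyphenoxy}dimethylsilane
Conditions: TBSOTf (2.3 equiv), Et3N (3 equiv), CH2Cl2, 0 °C
Reagents that add atoms: tert-butyldimethylsilyl trifluoromethanesulfonate (TBSOTf), CC(C)(C)[Si](C)(C)OS(=O)(=O)C(F)(F)F
Why: Silyl triflate/amine soft enolisation should silylate the phenol and convert the methyl ketone into its kinetic cross-conjugated silyl enol ether, giving the 2-silyloxy-1,3-diene with the (E)-styryl geometry unchanged.

Step 2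
Reactants: 2 bis-TBS diene; 3 (tert-butyldimethylsilyloxy)acetaldehyde
Product: 5 (2S,6R)-6-(hydroxymethyl)-2-[3-methoxy-4-(TBS-oxy)phenyl]oxan-4-one, via silyl enol ether cycloadduct 4 (not isolated)
Conditions: Cr(III)Cl complex of the Schiff base from (1R,2S)-1-amino-2-indanol and 3-(1-adamantyl)-5-methylsalicylaldehyde (5 mol %), 4 Å MS, acetone, rt; then 1 M HCl, THF, rt
Reagents that add atoms: none
Why: In this Lewis-acid-catalysed hetero-Diels–Alder reaction the diene CH2 terminus should add to the Re face of the catalyst-bound aldehyde through an endo transition state, which sets both ring stereocentres cis (C2 S, C6 R), and dilute acid then hydrolyses the silyl enol ether to the C4 ketone and cleaves the primary alkyl TBS ether while the aryl TBS ether survives.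

Step 3
Reactants: 5 hydroxymethyl oxanone
Product: 6 (2R,6S)-6-[3-methoxy-4-(TBS-oxy)phenyl]-4-oxooxane-2-carbaldehyde
Conditions: TEMPO (10 mol %), PhI(OAc)2 (1.2 equiv), CH2Cl2, rt; used without chromatography
Reagents that add atoms: none
Why: Oxoammonium (TEMPO/PhI(OAc)2) oxidation should take the primary alcohol to the aldehyde under non-basic conditions that spare the ketone, the aryl silyl ether and the stereocentre next to the formyl group.

Step 4
Reactants: 6 keto aldehyde; 7 tert-butyl[4-(chloromethyl)phenoxy]dimethylsilane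
Product: 10 (2S,6R)-6-{(1S)-1-hydroxy-2-[4-(TBS-oxy)phenyl]ethyl}-2-[3-methoxy-4-(TBS-oxy)phenyl]oxan-4-one, via benzylmagnesium chloride 8 (not isolated), via benzyltitanium triisopropoxide 9 (not isolated)
Conditions: 7, Mg, Et2O, 0 °C to rt; ClTi(OiPr)3, −78 °C; then 6, THF, −78 to −30 °C; sat. aq. NH4Cl
Reagents that add atoms: none
Why: Magnesium insertion into 7 and transmetalation with ClTi(OiPr)3 give a σ-benzyltitanium triisopropoxide, which adds 1,2 to the formyl carbon of 6 through an open, non-chelated transition state. The closest known reaction type is the non-chelation-controlled (Felkin–Anh) addition of alkyltitanium triisopropoxides to α-alkoxy aldehydes. No ring is closed. The new C1′ centre is controlled by the adjacent ring carbon C6: the C6–O1 bond lies anti to the incoming benzyl group and the nucleophile passes the small C6–H, which should give the 1′,6-anti, (1′S) alcohol. The step needs facial selectivity, which the weakly Lewis acidic, non-chelating Ti(OiPr)3 group secures once the magnesium salts have precipitated from ether. It also needs aldehyde-over-ketone selectivity, which the low reactivity of alkyltitanium triisopropoxides toward the C4 ketone below −30 °C secures.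

Step 5
Reactants: 10 bis-silyl ether
Product: 11 (2S,6R)-2-(4-hydroxy-3-methoxyphenyl)-6-[(1S)-1-hydroxy-2-(4-hydroxyphenyl)ethyl]oxan-4-one
Conditions: TBAF (2.5 equiv), AcOH (2.5 equiv), THF, 0 °C
Reagents that add atoms: none
Why: Fluoride should cleave both aryl silyl ethers, and the acetic acid buffer keeps the phenoxides from triggering a retro-oxa-Michael opening of the β-alkoxy ketone, so no stereocentre is touched.

**Compound list**

1 | dehydrozingerone, (E)-4-(4-hydroxy-3-methoxyphenyl)but-3-en-2-one | CC(=O)/C=C/c1ccc(O)c(OC)c1 | starting material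
2 | tert-butyl{4-[(1E)-3-(TBS-oxy)buta-1,3-dien-1-yl]-2-methoxyphenoxy}dimethylsilane | C=C(O[Si](C)(C)C(C)(C)C)/C=C/c1ccc(O[Si](C)(C)C(C)(C)C)c(OC)c1 | intermediate
3 | (tert-butyldimethylsilyloxy)acetaldehyde | O=CCO[Si](C)(C)C(C)(C)C | starting material
4 | (2R,6S)-4-(TBS-oxy)-2-[(TBS-oxy)methyl]-6-[3-methoxy-4-(TBS-oxy)phenyl]-3,6-dihydro-2H-pyran | COc1cc([C@@H]2C=C(O[Si](C)(C)C(C)(C)C)C[C@H](CO[Si](C)(C)C(C)(C)C)O2)ccc1O[Si](C)(C)C(C)(C)C | intermediate
5 | (2S,6R)-6-(hydroxymethyl)-2-[3-methoxy-4-(TBS-oxy)phenyl]oxan-4-one | COc1cc([C@@H]2CC(=O)C[C@H](CO)O2)ccc1O[Si](C)(C)C(C)(C)C | intermediate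
6 | (2R,6S)-6-[3-methoxy-4-(TBS-oxy)phenyl]-4-oxooxane-2-carbaldehyde | COc1cc([C@@H]2CC(=O)C[C@H](C=O)O2)ccc1O[Si](C)(C)C(C)(C)C | intermediate
7 | tert-butyl[4-(chloromethyl)phenoxy]dimethylsilane | ClCc1ccc(O[Si](C)(C)C(C)(C)C)cc1 | starting material
8 | [4-(TBS-oxy)benzyl]magnesium chloride | Cl[Mg]Cc1ccc(O[Si](C)(C)C(C)(C)C)cc1 | intermediate
9 | [4-(TBS-oxy)benzyl]titanium triisopropoxide | CC(C)O[Ti](OC(C)C)(OC(C)C)Cc1ccc(O[Si](C)(C)C(C)(C)C)cc1 | intermediate
10 | (2S,6R)-6-{(1S)-1-hydroxy-2-[4-(TBS-oxy)phenyl]ethyl}-2-[3-methoxy-4-(TBS-oxy)phenyl]oxan-4-one | COc1cc([C@@H]2CC(=O)C[C@H]([C@@H](O)Cc3ccc(O[Si](C)(C)C(C)(C)C)cc3)O2)ccc1O[Si](C)(C)C(C)(C)C | intermediate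
11 | (2S,6R)-2-(4-hydroxy-3-methoxyphenyl)-6-[(1S)-1-hydroxy-2-(4-hydroxyphenyl)ethyl]oxan-4-one | COc1cc([C@@H]2CC(=O)C[C@H]([C@@H](O)Cc3ccc(O)cc3)O2)ccc1O | target

**Step count**

Total steps: 5. Longest linear sequence: 5 steps (1 → 2 → 5 → 6 → 10 → 11).

**Steps most likely to fail**

Step 4 (key step). Facial discrimination may be poor if a chelated transition state, with a metal bridging the formyl oxygen and O1, competes with the Felkin–Anh pathway. Some reagent may also be lost to attack on the ring ketone. The fallback sets out from 6 and makes chelation the controlling element. One equivalent of Grignard reagent 8 is added inversely to 6 precomplexed with MgBr2·OEt2 in CH2Cl2 at −78 °C, which should give the 1′,6-syn alcohol (2S,6R)-6-{(1R)-1-hydroxy-2-[4-(TBS-oxy)phenyl]ethyl}-2-[3-methoxy-4-(TBS-oxy)phenyl]oxan-4-one F1. A Mitsunobu reaction (4-nitrobenzoic acid, PPh3, DIAD, toluene) then inverts C1′ to the (1S)-configured 4-nitrobenzoate F2. K2CO3 in methanol removes the ester and both aryl silyl ethers, and the fallback comes back to the route at 11.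

Step 2. The aryl-conjugated diene may turn over slowly, and an uncatalysed or stepwise Mukaiyama-aldol pathway may erode the enantio- and endo-selectivity. The fallback sets out from 1 and builds the ring by aldol reaction and oxa-Michael closure. TBSCl/imidazole gives the aryl silyl ether (E)-4-[3-methoxy-4-(TBS-oxy)phenyl]but-3-en-2-one F3. Its boron enolate is formed with Et3N and the B-chlorodiisopinocampheylborane antipode that delivers the (R)-carbinol, and it adds to aldehyde 3 to give the β-hydroxy enone (1E,5R)-5-hydroxy-1-[3-methoxy-4-(TBS-oxy)phenyl]-6-(TBS-oxy)hex-1-en-3-one F4. Aqueous HCl in THF should then bring about the 6-endo oxa-Michael closure under thermodynamic control (2,6-cis) and cleave the primary TBS ether, and the fallback comes back to the route at 5.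

Step 3. The keto aldehyde may be lost through hydration or oligomerisation, through epimerisation next to the formyl group, or through β-elimination that opens the oxanone ring during oxidation and handling. The fallback sets out from 2 and keeps the ring ketone masked until the end. The same Cr(III) catalyst is used with ethyl glyoxylate and no acidic work-up, which gives the ester cycloadduct ethyl (2R,6S)-4-(TBS-oxy)-6-[3-methoxy-4-(TBS-oxy)phenyl]-3,6-dihydro-2H-pyran-2-carboxylate F5. DIBAL-H in CH2Cl2 at −78 °C reduces it to the aldehyde (2R,6S)-4-(TBS-oxy)-6-[3-methoxy-4-(TBS-oxy)phenyl]-3,6-dihydro-2H-pyran-2-carbaldehyde F6. Titanium reagent 9 adds as in step 4 to give the alcohol (1S)-1-{(2R,6S)-4-(TBS-oxy)-6-[3-methoxy-4-(TBS-oxy)phenyl]-3,6-dihydro-2H-pyran-2-yl}-2-[4-(TBS-oxy)phenyl]ethan-1-ol F7. TBAF/AcOH removes all three silyl groups, the enol ether becoming the C4 ketone, and the fallback comes back to the route at 11.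

**Further compounds**

F1 | step 4 | (2S,6R)-6-{(1R)-1-hydroxy-2-[4-(TBS-oxy)phenyl]ethyl}-2-[3-methoxy-4-(TBS-oxy)phenyl]oxan-4-one | COc1cc([C@@H]2CC(=O)C[C@H]([C@H](O)Cc3ccc(O[Si](C)(C)C(C)(C)C)cc3)O2)ccc1O[Si](C)(C)C(C)(C)C
F2 | step 4 | (1S)-1-{(2R,6S)-6-[3-methoxy-4-(TBS-oxy)phenyl]-4-oxooxan-2-yl}-2-[4-(TBS-oxy)phenyl]ethyl 4-nitrobenzoate | COc1cc([C@@H]2CC(=O)C[C@H]([C@@H](OC(=O)c3ccc(cc3)[N+](=O)[O-])Cc3ccc(O[Si](C)(C)C(C)(C)C)cc3)O2)ccc1O[Si](C)(C)C(C)(C)C
F3 | step 2 | (E)-4-[3-methoxy-4-(TBS-oxy)phenyl]but-3-en-2-one | CC(=O)/C=C/c1ccc(O[Si](C)(C)C(C)(C)C)c(OC)c1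
F4 | step 2 | (1E,5R)-5-hydroxy-1-[3-methoxy-4-(TBS-oxy)phenyl]-6-(TBS-oxy)hex-1-en-3-one | COc1cc(/C=C/C(=O)C[C@H](CO[Si](C)(C)C(C)(C)C)O)ccc1O[Si](C)(C)C(C)(C)C
F5 | step 3 | ethyl (2R,6S)-4-(TBS-oxy)-6-[3-methoxy-4-(TBS-oxy)phenyl]-3,6-dihydro-2H-pyran-2-carboxylate | COc1cc([C@@H]2C=C(O[Si](C)(C)C(C)(C)C)C[C@H](C(=O)OCC)O2)ccc1O[Si](C)(C)C(C)(C)C
F6 | step 3 | (2R,6S)-4-(TBS-oxy)-6-[3-methoxy-4-(TBS-oxy)phenyl]-3,6-dihydro-2H-pyran-2-carbaldehyde | COc1cc([C@@H]2C=C(O[Si](C)(C)C(C)(C)C)C[C@H](C=O)O2)ccc1O[Si](C)(C)C(C)(C)C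
F7 | step 3 | (1S)-1-{(2R,6S)-4-(TBS-oxy)-6-[3-methoxy-4-(TBS-oxy)phenyl]-3,6-dihydro-2H-pyran-2-yl}-2-[4-(TBS-oxy)phenyl]ethan-1-ol | COc1cc([C@@H]2C=C(O[Si](C)(C)C(C)(C)C)C[C@H]([C@@H](O)Cc3ccc(O[Si](C)(C)C(C)(C)C)cc3)O2)ccc1O[Si](C)(C)C(C)(C)C
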